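**Retrosynthetic overview**

1. The target is a 1,5-diketone, O=C–C(quaternary)–C(quaternary)–CH2–C=O. Its acyl carbon and its CH2 sit cis on the cyclopentane, so joining these two carbons gives a cyclobutane cis-fused to the five-membered ring. The open chain is therefore the retro-aldol (de Mayo-type) opening product of a 2-acyl-1-alkenylcyclobutanol.
2. That cyclobutanol comes from (1R,5R)-1,5-dimethylbicyclo[3.2.0]heptan-6-one by aldol reaction at its only CH2 with the aryl-bearing (E)-pent-3-enal, then 1,2-addition of an (E)-alkenyllithium that brings the hydroxy-enone arm.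
3. The bicyclic ketone is cut at the bond between the two methyl-bearing quaternary carbons (and at CH2–C=O): intramolecular [2+2] cycloaddition of a chiral keteniminium ion made from an acyclic 2,6-dimethylhept-6-enamide of trans-2,5-dimethylpyrrolidine.
4. The aldehyde arm comes from an arylcopper and an (E)-allylic bromide (carboalumination of a butynyl silyl ether); the arene comes from 2-bromo-6-methylanisole by C–H borylation and oxidation.
5. Ring order: the cyclopentane (ring A) and the temporary cyclobutane close together in step 3; the cyclobutane is opened again in step 15; the benzene ring is bought.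

Key step: step 3

Assumption: amine 2 is defined as the enantiomer that gives the (1R,5R)-ketone 9 in step 3 (both antipodes are equally available); the temporary stereocentres of 6, 28, 30 and 31 are carried as mixtures because steps 3 and 15 erase them.

**Route**

Step 1
Reactants: 1 propanoyl chloride; 2 trans-2,5-dimethylpyrrolidine (as the single enantiomer giving 9 in step 3)
Product: 3 1-(trans-2,5-dimethylpyrrolidin-1-yl)propan-1-one
Conditions: Et3N, CH2Cl2, 0 °C to rt
Reagents that add atoms: none
Why: N-acylation of the secondary amine by the acid chloride with Et3N as HCl scavenger (Schotten–Baumann-type amide formation) leaves the two auxiliary stereocentres untouched.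

Step 2
Reactants: 3 1-(trans-2,5-dimethylpyrrolidin-1-yl)propan-1-one; 4 5-bromo-2-methylpent-1-ene
Product: 6 1-(trans-2,5-dimethylpyrrolidin-1-yl)-2,6-dimethylhept-6-en-1-one, via lithium amide enolate 5 (not isolated)
Conditions: LiN(iPr)2, THF, −78 °C; then 4, DMPU, −78 °C to rt
Reagents that add atoms: none
Why: SN2 alkylation of the lithium (Z)-amide enolate with the primary bromide installs the alkenyl chain, and the new α-stereocentre is of no consequence because step 3 makes this carbon trigonal.

Step 3
Reactants: 6 1-(trans-2,5-dimethylpyrrolidin-1-yl)-2,6-dimethylhept-6-en-1-one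
Product: 9 (1R,5R)-1,5-dimethylbicyclo[3.2.0]heptan-6-one, via keteniminium triflate 7 (not isolated), via cyclobutaniminium triflate 8 (not isolated)
Conditions: Tf2O, 2,4,6-collidine, ClCH2CH2Cl, 0 °C to reflux (0.02 M); then H2O, reflux; aq. NaHCO3
Reagents that add atoms: water, O
Why: O-triflation of the amide and loss of TfOH to collidine give the α,α-disubstituted keteniminium ion 7; its electrophilic central carbon is attacked by the CH2 terminus of the 1,1-disubstituted alkene while the developing tertiary cation is captured by the enamine carbon (asynchronous intramolecular keteniminium–alkene [2+2] cycloaddition), and hydrolysis of iminium 8 releases the cyclobutanone and the auxiliary. The closest known reaction type is the intramolecular [2+2] cycloaddition of keteniminium salts (and ketenes) of hept-6-enoic acid derivatives to bicyclo[3.2.0]heptan-6-ones, including the auxiliary-controlled asymmetric variant with C2-symmetric 2,5-dimethylpyrrolidine amides. The cyclopentane (ring A) closes in the 5-exo-trig mode by the bond between the two methyl-bearing carbons, and the cyclobutanone closes as the second bond of the cycloaddition. Both quaternary stereocentres arise here: their cis relation follows from suprafacial addition across the alkene and from the cis-only fusion of a bicyclo[3.2.0]heptane, and their absolute configuration from the auxiliary, the bond to the α-carbon forming on the side of the nitrogen substituent whose methyl group points away from the tether. The step needs regioselectivity for the [3.2.0] over the [3.1.1] skeleton, which the methyl group on the internal alkene carbon should secure by placing the positive charge on the tertiary carbon, and it needs cyclisation to outrun intermolecular reaction, which high dilution and the three-carbon tether should secure.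

Step 4
Reactants: 10 1-bromo-2-methoxy-3-methylbenzene (2-bromo-6-methylanisole)
Product: 12 3-bromo-4-methoxy-5-methylphenol, via aryl pinacol boronate 11 (not isolated)
Conditions: [Ir(OMe)(cod)]2 (cat.), 4,4'-di-tert-butyl-2,2'-bipyridine, B2pin2, THF, 80 °C; then aq. H2O2, NaOH, 0 °C
Reagents that add atoms: hydrogen peroxide, OO
Why: Iridium-catalysed aromatic C–H borylation is sterically governed and should select the only ring C–H without an ortho neighbour (para to OMe), and alkaline peroxide oxidation of the C–B bond then gives the phenol with the C–Br bond intact.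

Step 5
Reactants: 12 3-bromo-4-methoxy-5-methylphenol
Product: 13 (3-bromo-4-methoxy-5-methylphenoxy)(tert-butyl)dimethylsilane
Conditions: TBSCl, imidazole, DMF, rt
Reagents that add atoms: tert-butyldimethylsilyl chloride, CC(C)(C)[Si](C)(C)Cl
Why: Imidazole-mediated O-silylation masks the acidic phenol for the organolithium steps that follow.

Step 6
Reactants: 14 (but-3-yn-1-yloxy)(tert-butyl)dimethylsilane
Product: 16 (E)-5-(tert-butyldimethylsilyloxy)-3-methylpent-2-en-1-ol, via alkenylalane 15 (not isolated)
Conditions: Me3Al, Cp2ZrCl2 (20 mol%), CH2Cl2, 0 °C to rt; then n-BuLi, THF, −78 °C; (CH2O)n, −78 °C to rt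
Reagents that add atoms: trimethylaluminium, C[Al](C)C; formaldehyde (as paraformaldehyde), C=O
Why: Zirconium-catalysed syn-carboalumination (Negishi carboalumination) puts methyl on the internal and aluminium on the terminal alkyne carbon, fixing the (E)-trisubstituted alkene, and the derived alanate adds to formaldehyde with retention.

Step 7
Reactants: 16 (E)-5-(tert-butyldimethylsilyloxy)-3-methylpent-2-en-1-ol
Product: 17 (E)-[(5-bromo-3-methylpent-3-en-1-yl)oxy](tert-butyl)dimethylsilane
Conditions: CBr4, PPh3, CH2Cl2, 0 °C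
Reagents that add atoms: tetrabromomethane, BrC(Br)(Br)Br
Why: Appel bromination converts the primary allylic alcohol to the bromide under neutral conditions, without allylic transposition or loss of alkene geometry.

Step 8
Reactants: 13 (3-bromo-4-methoxy-5-methylphenoxy)(tert-butyl)dimethylsilane; 17 (E)-[(5-bromo-3-methylpent-3-en-1-yl)oxy](tert-butyl)dimethylsilane
Product: 20 (E)-tert-butyl{3-[5-(tert-butyldimethylsilyloxy)-3-methylpent-2-en-1-yl]-4-methoxy-5-methylphenoxy}dimethylsilane, via aryllithium 18 (not isolated), via arylcopper 19 (not isolated)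
Conditions: 13, n-BuLi, THF, −78 °C; CuBr·SMe2, −78 to −40 °C; then 17, −78 to 0 °C
Reagents that add atoms: none
Why: Bromine–lithium exchange, transmetalation to the arylcopper and SN2 substitution of the primary allylic bromide (copper-mediated allylic arylation) join arene and chain at the unsubstituted allylic terminus with retention of the (E)-alkene.

Step 9
Reactants: 20 (E)-tert-butyl{3-[5-(tert-butyldimethylsilyloxy)-3-methylpent-2-en-1-yl]-4-methoxy-5-methylphenoxy}dimethylsilane
Product: 21 (E)-5-[5-(tert-butyldimethylsilyloxy)-2-methoxy-3-methylphenyl]-3-methylpent-3-en-1-ol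
Conditions: camphorsulfonic acid (cat.), MeOH/CH2Cl2, 0 °C
Reagents that add atoms: none
Why: Acid-catalysed methanolysis cleaves the primary alkyl silyl ether much faster than the less basic aryl silyl ether (chemoselective desilylation).

Step 10
Reactants: 21 (E)-5-[5-(tert-butyldimethylsilyloxy)-2-methoxy-3-methylphenyl]-3-methylpent-3-en-1-ol
Product: 22 (E)-5-[5-(tert-butyldimethylsilyloxy)-2-methoxy-3-methylphenyl]-3-methylpent-3-enal
Conditions: Dess–Martin periodinane, NaHCO3, CH2Cl2, 0 °C; used at once
Reagents that add atoms: none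
Why: Dess–Martin oxidation under bicarbonate buffer should give the β,γ-unsaturated aldehyde without migration of the double bond into conjugation.

Step 11
Reactants: 23 2-methylbut-3-yn-2-ol
Product: 24 triethyl[(2-methylbut-3-yn-2-yl)oxy]silane
Conditions: Et3SiCl, imidazole, DMAP (cat.), DMF, rt
Reagents that add atoms: chlorotriethylsilane, CC[Si](Cl)(CC)CC
Why: O-silylation protects the tertiary propargylic alcohol as an ether that tolerates t-BuLi.

Step 12
Reactants: 24 triethyl[(2-methylbut-3-yn-2-yl)oxy]silane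
Product: 26 (E)-triethyl[(4-iodo-2-methylbut-3-en-2-yl)oxy]silane, via alkenylzirconocene chloride 25 (not isolated)
Conditions: Cp2Zr(H)Cl, THF, rt; then I2, 0 °C
Reagents that add atoms: iodine, II
Why: Hydrozirconation adds Zr–H syn with zirconium at the terminal carbon, and iodinolysis proceeds with retention to give the (E)-alkenyl iodide.

Step 13
Reactants: 9 (1R,5R)-1,5-dimethylbicyclo[3.2.0]heptan-6-one; 22 (E)-5-[5-(tert-butyldimethylsilyloxy)-2-methoxy-3-methylphenyl]-3-methylpent-3-enal
Product: 28 (1R,5R)-7-{(E)-5-[5-(tert-butyldimethylsilyloxy)-2-methoxy-3-methylphenyl]-1-hydroxy-3-methylpent-3-en-1-yl}-1,5-dimethylbicyclo[3.2.0]heptan-6-one, via lithium enolate 27 (not isolated)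
Conditions: 9, LiN(iPr)2, THF, −78 °C; then 22, −78 °C; AcOH
Reagents that add atoms: none
Why: Only the CH2 of 9 can be enolised (the other α-carbon is quaternary), and kinetic aldol addition of this lithium enolate to the aldehyde at −78 °C forms the side-chain C–C bond, the two new stereocentres being temporary and needing no control.

Step 14
Reactants: 26 (E)-triethyl[(4-iodo-2-methylbut-3-en-2-yl)oxy]silane; 28 (1R,5R)-7-{(E)-5-[5-(tert-butyldimethylsilyloxy)-2-methoxy-3-methylphenyl]-1-hydroxy-3-methylpent-3-en-1-yl}-1,5-dimethylbicyclo[3.2.0]heptan-6-one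
Product: 30 (1R,5R)-7-{(E)-5-[5-(tert-butyldimethylsilyloxy)-2-methoxy-3-methylphenyl]-1-hydroxy-3-methylpent-3-en-1-yl}-1,5-dimethyl-6-[(E)-3-methyl-3-(triethylsilyloxy)but-1-en-1-yl]bicyclo[3.2.0]heptan-6-ol, via alkenyllithium 29 (not isolated)
Conditions: 26 (2.5 equiv), t-BuLi (5 equiv), Et2O, −78 °C; then 28, THF, −78 °C; H2O
Reagents that add atoms: none
Why: Iodine–lithium exchange with retention gives the (E)-alkenyllithium (its trans geometry precludes silyl migration to carbon), one equivalent deprotonates the hydroxyl group and a second undergoes 1,2-addition to the strained cyclobutanone carbonyl, the new carbinol centre being temporary.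

Step 15
Reactants: 30 (1R,5R)-7-{(E)-5-[5-(tert-butyldimethylsilyloxy)-2-methoxy-3-methylphenyl]-1-hydroxy-3-methylpent-3-en-1-yl}-1,5-dimethyl-6-[(E)-3-methyl-3-(triethylsilyloxy)but-1-en-1-yl]bicyclo[3.2.0]heptan-6-ol
Product: 32 (E)-1-[(1R,2R)-2-{(E)-6-[5-(tert-butyldimethylsilyloxy)-2-methoxy-3-methylphenyl]-4-methyl-2-oxohex-4-en-1-yl}-1,2-dimethylcyclopentyl]-4-methyl-4-(triethylsilyloxy)pent-2-en-1-one, via cyclobutanol hydroxy ketone 31 (not isolated)
Conditions: Dess–Martin periodinane, NaHCO3, CH2Cl2, 0 °C to rt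
Reagents that add atoms: none
Why: Dess–Martin oxidation of the secondary alcohol gives a β-hydroxy ketone whose cyclobutanol C–C bond should cleave spontaneously by strain-driven retro-aldol reaction (de Mayo-type fragmentation), unveiling the enone and the CH2–ketone and erasing all three temporary stereocentres, while the two quaternary centres cannot epimerise.

Step 16
Reactants: 32 (E)-1-[(1R,2R)-2-{(E)-6-[5-(tert-butyldimethylsilyloxy)-2-methoxy-3-methylphenyl]-4-methyl-2-oxohex-4-en-1-yl}-1,2-dimethylcyclopentyl]-4-methyl-4-(triethylsilyloxy)pent-2-en-1-one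
Product: 33 (E)-4-hydroxy-1-[(1R,2R)-2-{(E)-6-(5-hydroxy-2-methoxy-3-methylphenyl)-4-methyl-2-oxohex-4-en-1-yl}-1,2-dimethylcyclopentyl]-4-methylpent-2-en-1-one (target)
Conditions: Bu4NF, AcOH, THF, 0 °C to rt
Reagents that add atoms: none
Why: Acetic acid-buffered fluoride cleaves the aryl and the tertiary silyl ether (desilylation) under conditions that should be too mild to move the β,γ-double bond into conjugation.

**Compound list**

1 | propanoyl chloride | CCC(=O)Cl | starting material
2 | trans-2,5-dimethylpyrrolidine (single enantiomer; the SMILES of 2, 3 and 5–8 omit the configuration of this auxiliary) | CC1CCC(C)N1 | starting material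
3 | 1-(trans-2,5-dimethylpyrrolidin-1-yl)propan-1-one | CCC(=O)N1C(C)CCC1C | intermediate
4 | 5-bromo-2-methylpent-1-ene | C=C(C)CCCBr | starting material
5 | lithium (Z)-1-(trans-2,5-dimethylpyrrolidin-1-yl)prop-1-en-1-olate (not isolated) | C/C=C(\O[Li])N1C(C)CCC1C | intermediate
6 | 1-(trans-2,5-dimethylpyrrolidin-1-yl)-2,6-dimethylhept-6-en-1-one (configuration at C2 of the acyl chain not defined) | C=C(C)CCCC(C)C(=O)N1C(C)CCC1C | intermediate
7 | 1-(2,6-dimethylhepta-1,6-dien-1-ylidene)-trans-2,5-dimethylpyrrolidin-1-ium triflate (not isolated) | C=C(C)CCCC(C)=C=[N+]1C(C)CCC1C.[O-]S(=O)(=O)C(F)(F)F | intermediate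
8 | 1-[(1R,5R)-1,5-dimethylbicyclo[3.2.0]heptan-6-ylidene]-trans-2,5-dimethylpyrrolidin-1-ium triflate (not isolated) | CC1CCC(C)[N+]1=C2C[C@@]3(C)CCC[C@@]23C.[O-]S(=O)(=O)C(F)(F)F | intermediate
9 | (1R,5R)-1,5-dimethylbicyclo[3.2.0]heptan-6-one | O=C2C[C@@]1(C)CCC[C@]12C | intermediate
10 | 1-bromo-2-methoxy-3-methylbenzene | COc1c(C)cccc1Br | starting material
11 | 2-(3-bromo-4-methoxy-5-methylphenyl)-4,4,5,5-tetramethyl-1,3,2-dioxaborolane (not isolated) | COc1c(C)cc(B2OC(C)(C)C(C)(C)O2)cc1Br | intermediate
12 | 3-bromo-4-methoxy-5-methylphenol | COc1c(C)cc(O)cc1Br | intermediate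
13 | (3-bromo-4-methoxy-5-methylphenoxy)(tert-butyl)dimethylsilane | COc1c(C)cc(O[Si](C)(C)C(C)(C)C)cc1Br | intermediate
14 | (but-3-yn-1-yloxy)(tert-butyl)dimethylsilane | C#CCCO[Si](C)(C)C(C)(C)C | starting material
15 | (E)-[4-(tert-butyldimethylsilyloxy)-2-methylbut-1-en-1-yl]dimethylalane (not isolated) | C[Al](C)/C=C(\C)CCO[Si](C)(C)C(C)(C)C | intermediate
16 | (E)-5-(tert-butyldimethylsilyloxy)-3-methylpent-2-en-1-ol | OC/C=C(\C)CCO[Si](C)(C)C(C)(C)C | intermediate
17 | (E)-[(5-bromo-3-methylpent-3-en-1-yl)oxy](tert-butyl)dimethylsilane | BrC/C=C(\C)CCO[Si](C)(C)C(C)(C)C | intermediate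
18 | [5-(tert-butyldimethylsilyloxy)-2-methoxy-3-methylphenyl]lithium (not isolated) | [Li]c1cc(O[Si](C)(C)C(C)(C)C)cc(C)c1OC | intermediate
19 | [5-(tert-butyldimethylsilyloxy)-2-methoxy-3-methylphenyl]copper (not isolated) | [Cu]c1cc(O[Si](C)(C)C(C)(C)C)cc(C)c1OC | intermediate
20 | (E)-tert-butyl{3-[5-(tert-butyldimethylsilyloxy)-3-methylpent-2-en-1-yl]-4-methoxy-5-methylphenoxy}dimethylsilane | COc1c(C)cc(O[Si](C)(C)C(C)(C)C)cc1C/C=C(\C)CCO[Si](C)(C)C(C)(C)C | intermediate
21 | (E)-5-[5-(tert-butyldimethylsilyloxy)-2-methoxy-3-methylphenyl]-3-methylpent-3-en-1-ol | COc1c(C)cc(O[Si](C)(C)C(C)(C)C)cc1C/C=C(\C)CCO | intermediate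
22 | (E)-5-[5-(tert-butyldimethylsilyloxy)-2-methoxy-3-methylphenyl]-3-methylpent-3-enal | COc1c(C)cc(O[Si](C)(C)C(C)(C)C)cc1C/C=C(\C)CC=O | intermediate
23 | 2-methylbut-3-yn-2-ol | C#CC(C)(C)O | starting material
24 | triethyl[(2-methylbut-3-yn-2-yl)oxy]silane | C#CC(C)(C)O[Si](CC)(CC)CC | intermediate
25 | chlorobis(cyclopentadienyl)[(E)-3-methyl-3-(triethylsilyloxy)but-1-en-1-yl]zirconium (not isolated) | Cl[Zr](/C=C/C(C)(C)O[Si](CC)(CC)CC)(C1C=CC=C1)C1C=CC=C1 | intermediate
26 | (E)-triethyl[(4-iodo-2-methylbut-3-en-2-yl)oxy]silane | I/C=C/C(C)(C)O[Si](CC)(CC)CC | intermediate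
27 | lithium (1R,5R)-1,5-dimethylbicyclo[3.2.0]hept-6-en-6-olate (not isolated) | [Li]OC1=C[C@@]2(C)CCC[C@@]12C | intermediate
28 | (1R,5R)-7-{(E)-5-[5-(tert-butyldimethylsilyloxy)-2-methoxy-3-methylphenyl]-1-hydroxy-3-methylpent-3-en-1-yl}-1,5-dimethylbicyclo[3.2.0]heptan-6-one (mixture at C7 and at the carbinol carbon) | COc1c(C)cc(O[Si](C)(C)C(C)(C)C)cc1C/C=C(\C)CC(O)C1C(=O)[C@]2(C)CCC[C@]12C | intermediate
29 | [(E)-3-methyl-3-(triethylsilyloxy)but-1-en-1-yl]lithium (not isolated) | [Li]/C=C/C(C)(C)O[Si](CC)(CC)CC | intermediate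
30 | (1R,5R)-7-{(E)-5-[5-(tert-butyldimethylsilyloxy)-2-methoxy-3-methylphenyl]-1-hydroxy-3-methylpent-3-en-1-yl}-1,5-dimethyl-6-[(E)-3-methyl-3-(triethylsilyloxy)but-1-en-1-yl]bicyclo[3.2.0]heptan-6-ol (mixture at C6, C7 and the side-chain carbinol carbon) | COc1c(C)cc(O[Si](C)(C)C(C)(C)C)cc1C/C=C(\C)CC(O)C1C(O)(/C=C/C(C)(C)O[Si](CC)(CC)CC)[C@]2(C)CCC[C@]12C | intermediate
31 | (E)-5-[5-(tert-butyldimethylsilyloxy)-2-methoxy-3-methylphenyl]-1-{(1R,5R)-6-hydroxy-1,5-dimethyl-6-[(E)-3-methyl-3-(triethylsilyloxy)but-1-en-1-yl]bicyclo[3.2.0]heptan-7-yl}-3-methylpent-3-en-1-one (not isolated) | COc1c(C)cc(O[Si](C)(C)C(C)(C)C)cc1C/C=C(\C)CC(=O)C1C(O)(/C=C/C(C)(C)O[Si](CC)(CC)CC)[C@]2(C)CCC[C@]12C | intermediate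
32 | (E)-1-[(1R,2R)-2-{(E)-6-[5-(tert-butyldimethylsilyloxy)-2-methoxy-3-methylphenyl]-4-methyl-2-oxohex-4-en-1-yl}-1,2-dimethylcyclopentyl]-4-methyl-4-(triethylsilyloxy)pent-2-en-1-one | COc1c(C)cc(O[Si](C)(C)C(C)(C)C)cc1C/C=C(\C)CC(=O)C[C@@]1(C)CCC[C@@]1(C)C(=O)/C=C/C(C)(C)O[Si](CC)(CC)CC | intermediate
33 | (E)-4-hydroxy-1-[(1R,2R)-2-{(E)-6-(5-hydroxy-2-methoxy-3-methylphenyl)-4-methyl-2-oxohex-4-en-1-yl}-1,2-dimethylcyclopentyl]-4-methylpent-2-en-1-one | COc1c(C)cc(O)cc1C/C=C(\C)CC(=O)C[C@@]1(C)CCC[C@@]1(C)C(=O)/C=C/C(C)(C)O | target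

**Step count**

Total steps: 16.
Longest linear sequence: 9 steps (steps 6, 7, 8, 9, 10, 13, 14, 15, 16; the arene branch through steps 4 and 5 is equally long).

**Steps most likely to fail**

Step 3. The auxiliary may discriminate the two faces of the disubstituted keteniminium ion poorly, or the cationic intermediate may lose a proton before the second bond closes. The fallback sets out from bromide 4. Alkylation of the dianion of propanoic acid (LiN(iPr)2, 2 equiv) with 4 should give racemic 2,6-dimethylhept-6-enoic acid F1. Oxalyl chloride converts it to 2,6-dimethylhept-6-enoyl chloride F2. Et3N in refluxing toluene generates 2,6-dimethylhepta-1,6-dien-1-one F3 (the ketene, not isolated), which should close by the thermal intramolecular ketene–alkene [2+2] cycloaddition to racemic cis-1,5-dimethylbicyclo[3.2.0]heptan-6-one F4. Preparative chromatography on a chiral stationary phase separates 9 from (1S,5S)-1,5-dimethylbicyclo[3.2.0]heptan-6-one F5, and the route resumes at 9.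

Step 13. Proton transfer from the doubly activated CH2 of aldehyde 22 to the hindered lithium enolate, with drift of the double bond into conjugation, may outrun C–C bond formation. The fallback sets out from 9. LiN(iPr)2 and Me3SiCl should give (1R,5R)-1,5-dimethyl-6-(trimethylsilyloxy)bicyclo[3.2.0]hept-6-ene F6, which adds to 22 under BF3·OEt2 at −78 °C (Mukaiyama aldol, no basic enolate present) and returns to the route at 28.

Step 14. Deprotonation of the α-branched cyclobutanone and retro-aldol cleavage of the lithium aldolate may compete with 1,2-addition to the crowded carbonyl group. The fallback sets out from 28 and alkyne 24. The lithium acetylide of 24 (n-BuLi, THF, −78 °C), a slimmer and less basic nucleophile, should add to 28 to give (1R,5R)-7-{(E)-5-[5-(tert-butyldimethylsilyloxy)-2-methoxy-3-methylphenyl]-1-hydroxy-3-methylpent-3-en-1-yl}-1,5-dimethyl-6-[3-methyl-3-(triethylsilyloxy)but-1-yn-1-yl]bicyclo[3.2.0]heptan-6-ol F7. Hydroxyl-directed trans-hydroalumination with NaAlH2(OCH2CH2OMe)2 then reduces the alkyne to the (E)-alkene and returns to the route at 30.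

**Further compounds**

F1 | step 3 | 2,6-dimethylhept-6-enoic acid (racemic) | C=C(C)CCCC(C)C(=O)O
F2 | step 3 | 2,6-dimethylhept-6-enoyl chloride (racemic) | C=C(C)CCCC(C)C(=O)Cl
F3 | step 3 | 2,6-dimethylhepta-1,6-dien-1-one (ketene, not isolated) | C=C(C)CCCC(C)=C=O
F4 | step 3 | cis-1,5-dimethylbicyclo[3.2.0]heptan-6-one (racemic) | O=C1CC2(C)CCCC12C
F5 | step 3 | (1S,5S)-1,5-dimethylbicyclo[3.2.0]heptan-6-one | O=C2C[C@]1(C)CCC[C@@]12C
F6 | step 13 | (1R,5R)-1,5-dimethyl-6-(trimethylsilyloxy)bicyclo[3.2.0]hept-6-ene | C[Si](C)(C)OC1=C[C@@]2(C)CCC[C@@]12C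
F7 | step 14 | (1R,5R)-7-{(E)-5-[5-(tert-butyldimethylsilyloxy)-2-methoxy-3-methylphenyl]-1-hydroxy-3-methylpent-3-en-1-yl}-1,5-dimethyl-6-[3-methyl-3-(triethylsilyloxy)but-1-yn-1-yl]bicyclo[3.2.0]heptan-6-ol | COc1c(C)cc(O[Si](C)(C)C(C)(C)C)cc1C/C=C(\C)CC(O)C1C(O)(C#CC(C)(C)O[Si](CC)(CC)CC)[C@]2(C)CCC[C@]12C
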